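**Plan**

- Retrosynthesis: remove the 17 benzyl groups and both gallates; cut the CH2–aryl bond of the chalcan arm (terminal epoxide + 2,4,6-tris(benzyloxy)phenyllithium); cut the C8–CH(aryl) bond (Friedel–Crafts opening of a cis-aryl epoxide by C8 of ring A); last, open ring C of the flavan at C3–C4 and O1–C8a.
- Enabling feature: in ring C the methylene C4 sits on C4a and O1 on the neighbouring ring-A carbon C8a, while O1–C2–C3 is the oxygen/α-carbon pair of the enolate of the ring-B aryl methyl ketone. A 2-bromobenzyl bromide (benzylic and aryl electrophile) and that enolate (C- then O-nucleophile) therefore close ring C in one flask as an achiral 2-aryl-4H-chromene.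
- Forward order: ring-A dibromide + ring-B ketone → ring C (4H-chromene) → hydroboration to the trans-flavan-3-ol → C8 alkylation by an epoxy tosylate → terminal epoxide → aryllithium opening (phloroglucinol ring) → two gallates → hydrogenolysis.
- Stereochemistry: C2/C3 (2S,3R) are set together by one reagent-controlled syn hydroboration of the flat C2=C3 bond; the side-chain carbinol carbon (S) comes from a Sharpless epoxidation of a Z-allylic alcohol; the diarylmethine (R) comes from inversion in the epoxide opening.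

Key step: step 5

Assumption: the benzyl-protected arenes, the trihydroxyacetophenone and the protected gallic acid used as starting materials are catalogue compounds, and the facial sense of monoisopinocampheylborane on the 2-aryl-4H-chromene is taken to follow that known for 1-arylcycloalkenes (the antipodal borane would be used if it proves opposite).

**Route**

Step 1
Reactants: 1 1,3-bis(benzyloxy)-5-bromobenzene
Product: 2 2,4-bis(benzyloxy)-6-bromobenzaldehyde
Conditions: POCl3, DMF, 0 → 70 °C; then aq. NaOAc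
Reagents that add atoms: N,N-dimethylformamide CN(C)C=O; water O
Why: Vilsmeier–Haack formylation should occur at the position para to one benzyloxy group and ortho to the other that is flanked by bromine, which is less hindered than the site between the two ethers, so the aldehyde carbon (future C4) ends up ortho to bromine (future C8a).

Step 2
Reactants: 2 2,4-bis(benzyloxy)-6-bromobenzaldehyde
Product: 3 [2,4-bis(benzyloxy)-6-bromophenyl]methanol
Conditions: NaBH4, THF/MeOH, 0 °C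
Reagents that add atoms: none
Why: Borohydride reduction of the aryl aldehyde to the benzylic alcohol leaves the aryl bromide and the benzyl ethers untouched.

Step 3
Reactants: 3 [2,4-bis(benzyloxy)-6-bromophenyl]methanol
Product: 4 1,5-bis(benzyloxy)-3-bromo-2-(bromomethyl)benzene
Conditions: PBr3, CH2Cl2, 0 °C; used crude and cold
Reagents that add atoms: phosphorus tribromide BrP(Br)Br
Why: PBr3 converts the benzylic alcohol into the bromide under non-ionising conditions; because this 2,4-dialkoxybenzyl bromide ionises easily it should be taken directly into step 5.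

Step 4
Reactants: 5 1-(3,4,5-trihydroxyphenyl)ethanone
Product: 6 1-[3,4,5-tris(benzyloxy)phenyl]ethanone
Conditions: BnBr (3.3 equiv), K2CO3, DMF, 60 °C
Reagents that add atoms: benzyl bromide BrCc1ccccc1
Why: Williamson etherification of the three phenols under carbonate conditions, which do not enolise the methyl ketone.

Step 5
Reactants: 4 1,5-bis(benzyloxy)-3-bromo-2-(bromomethyl)benzene; 6 1-[3,4,5-tris(benzyloxy)phenyl]ethanone
Product: 9 5,7-bis(benzyloxy)-2-[3,4,5-tris(benzyloxy)phenyl]-4H-chromene, via lithium enolate 7 (not isolated), via bromo ketone 8 (not isolated)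
Conditions: 6 (slight excess), LiN(SiMe3)2, THF, −78 °C; add 4, −78 → 0 °C; then Pd2(dba)3 (cat.), DPEphos (cat.), Cs2CO3, toluene, 100 °C, same flask
Reagents that add atoms: none
Why: The lithium enolate 7 is C-benzylated by the benzylic bromide of 4 (SN2, forming C3–C4) to give ketone 8, after which zerovalent palladium inserts into the C8a–Br bond, 8 is enolised by the carbonate and binds to divalent palladium through oxygen, and C–O reductive elimination forms O1–C8a. The closest known reaction types are the tandem C-benzylation/intramolecular enolate O-arylation of 2-halobenzyl halides with 1,3-dicarbonyl compounds and the palladium- or copper-catalysed O-arylation of simple ketone enolates to benzofurans and 4H-chromenes. Ring C closes in the second stage by reductive elimination from a seven-membered oxapalladacycle, formally a 6-exo attack of the enolate oxygen on the aryl carbon C8a. No stereocentre is created, because C2 and C3 leave the step as the sp2 carbons of an enol ether and are set together in step 6. The step needs C- over O-benzylation and mono- over dialkylation (lithium enolate in THF at low temperature, ketone in slight excess), insertion at the aryl and not the benzylic bromide (the benzylic bromide is consumed before palladium is added), O- over C-arylation (8 has one enolisable position, C3, and C-arylation would need a four-membered ring) and no migration of the double bond towards ring A (weak carbonate base).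

Step 6
Reactants: 9 5,7-bis(benzyloxy)-2-[3,4,5-tris(benzyloxy)phenyl]-4H-chromene
Product: 11 (2S,3R)-5,7-bis(benzyloxy)-2-[3,4,5-tris(benzyloxy)phenyl]chroman-3-ol (2,3-trans), via trans-alkylborane 10 (not isolated)
Conditions: monoisopinocampheylborane (IpcBH2, prepared from (−)-α-pinene), THF, −25 °C; then NaOH, H2O2, 0 °C → rt
Reagents that add atoms: hydrogen peroxide OO
Why: Asymmetric hydroboration–oxidation: the B–H bond adds syn across C2=C3 with boron on C3 (β to O1, away from the aryl-bearing carbon) and hydrogen on C2 from the same face, so oxidation with retention should give the 2,3-trans alcohol, the face being chosen by the isopinocampheyl group and expected, by analogy with 1-arylcycloalkenes, to give (2S,3R).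

Step 7
Reactants: 11 (2S,3R)-5,7-bis(benzyloxy)-2-[3,4,5-tris(benzyloxy)phenyl]chroman-3-ol
Product: 12 tert-butyl{[(2S,3R)-5,7-bis(benzyloxy)-2-[3,4,5-tris(benzyloxy)phenyl]chroman-3-yl]oxy}dimethylsilane
Conditions: TBSCl, imidazole, DMF, rt
Reagents that add atoms: tert-butyldimethylsilyl chloride CC(C)(C)[Si](C)(C)Cl
Why: Silylation masks the only hydroxyl group, so that it neither opens the epoxide in step 12 nor quenches the aryllithium in step 15, with a group orthogonal to benzyl ethers.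

Step 8
Reactants: 13 3,4,5-tris(benzyloxy)benzaldehyde
Product: 14 ethyl (Z)-3-[3,4,5-tris(benzyloxy)phenyl]prop-2-enoate
Conditions: (2-MeC6H4O)2P(O)CH2CO2Et, NaH, THF, −78 → 0 °C
Reagents that add atoms: ethyl 2-[bis(2-methylphenoxy)phosphoryl]acetate CCOC(=O)CP(=O)(Oc1ccccc1C)Oc1ccccc1C
Why: Horner–Wadsworth–Emmons olefination with a diaryl phosphonoacetate, whose fast, irreversible elimination from the syn adduct should give the Z enoate from an aromatic aldehyde.

Step 9
Reactants: 14 ethyl (Z)-3-[3,4,5-tris(benzyloxy)phenyl]prop-2-enoate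
Product: 15 (Z)-3-[3,4,5-tris(benzyloxy)phenyl]prop-2-en-1-ol
Conditions: i-Bu2AlH, CH2Cl2, −78 °C; aq. KNaC4H4O6 (tartrate) work-up
Reagents that add atoms: none
Why: 1,2-Reduction of the enoate by the aluminium hydride at low temperature gives the allylic alcohol without isomerising the Z double bond.

Step 10
Reactants: 15 (Z)-3-[3,4,5-tris(benzyloxy)phenyl]prop-2-en-1-ol
Product: 16 [(2S,3R)-3-[3,4,5-tris(benzyloxy)phenyl]oxiran-2-yl]methanol (cis epoxide)
Conditions: Ti(OiPr)4 (cat.), L-(+)-diethyl tartrate (cat.), t-BuOOH, 4 Å molecular sieves, CH2Cl2, −20 °C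
Reagents that add atoms: tert-butyl hydroperoxide CC(C)(C)OO
Why: Sharpless asymmetric epoxidation, in which the titanium–L-tartrate complex delivers oxygen to one face of the allylic alcohol to set (2S) and the Z geometry is carried stereospecifically into the cis (2S,3R) epoxide.

Step 11
Reactants: 16 [(2S,3R)-3-[3,4,5-tris(benzyloxy)phenyl]oxiran-2-yl]methanol
Product: 17 [(2S,3R)-3-[3,4,5-tris(benzyloxy)phenyl]oxiran-2-yl]methyl 4-methylbenzenesulfonate
Conditions: TsCl, Et3N, DMAP (cat.), CH2Cl2, 0 °C; recrystallise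
Reagents that add atoms: 4-methylbenzenesulfonyl chloride Cc1ccc(cc1)S(Cl)(=O)=O
Why: Sulfonylation of the primary alcohol installs the leaving group for step 13 and gives a crystalline derivative by which the enantiomeric purity of this Z-derived epoxide can be raised.

Step 12
Reactants: 12 tert-butyl{[(2S,3R)-5,7-bis(benzyloxy)-2-[3,4,5-tris(benzyloxy)phenyl]chroman-3-yl]oxy}dimethylsilane; 17 [(2S,3R)-3-[3,4,5-tris(benzyloxy)phenyl]oxiran-2-yl]methyl 4-methylbenzenesulfonate
Product: 18 (2R,3R)-3-[(2S,3R)-5,7-bis(benzyloxy)-3-(tert-butyldimethylsilyloxy)-2-[3,4,5-tris(benzyloxy)phenyl]chroman-8-yl]-2-hydroxy-3-[3,4,5-tris(benzyloxy)phenyl]propyl 4-methylbenzenesulfonate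
Conditions: BF3·OEt2, CH2Cl2, −78 °C (12 in excess, recovered)
Reagents that add atoms: none
Why: Lewis-acid-promoted Friedel–Crafts alkylation in which C8 of ring A, the more accessible nucleophilic position of the 5,7-dialkoxy ring as in 4→8 flavan couplings, opens the epoxide at its benzylic carbon from the side opposite to oxygen, so that inversion gives the (R) diarylmethine while the carbinol carbon keeps its configuration and the tosylate stays intact.

Step 13
Reactants: 18 (2R,3R)-3-[(2S,3R)-5,7-bis(benzyloxy)-3-(tert-butyldimethylsilyloxy)-2-[3,4,5-tris(benzyloxy)phenyl]chroman-8-yl]-2-hydroxy-3-[3,4,5-tris(benzyloxy)phenyl]propyl 4-methylbenzenesulfonate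
Product: 19 tert-butyl{[(2S,3R)-5,7-bis(benzyloxy)-8-{(R)-[(2R)-oxiran-2-yl][3,4,5-tris(benzyloxy)phenyl]methyl}-2-[3,4,5-tris(benzyloxy)phenyl]chroman-3-yl]oxy}dimethylsilane
Conditions: K2CO3, MeOH/THF, 0 °C → rt
Reagents that add atoms: none
Why: Intramolecular Williamson etherification (3-exo-tet) of the secondary alkoxide onto the primary tosylate moves the epoxide to the chain terminus without touching a stereocentre.

Step 14
Reactants: 20 1,3,5-tris(benzyloxy)benzene
Product: 21 1,3,5-tris(benzyloxy)-2-bromobenzene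
Conditions: NBS (1 equiv), CH2Cl2, 0 °C
Reagents that add atoms: N-bromosuccinimide O=C1CCC(=O)N1Br
Why: Electrophilic aromatic bromination of the phloroglucinol triether, whose three free positions are equivalent, should stop at the monobromide with one equivalent of reagent at low temperature.

Step 15
Reactants: 19 tert-butyl{[(2S,3R)-5,7-bis(benzyloxy)-8-{(R)-[(2R)-oxiran-2-yl][3,4,5-tris(benzyloxy)phenyl]methyl}-2-[3,4,5-tris(benzyloxy)phenyl]chroman-3-yl]oxy}dimethylsilane; 21 1,3,5-tris(benzyloxy)-2-bromobenzene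
Product: 23 (1R,2S)-1-[(2S,3R)-5,7-bis(benzyloxy)-3-(tert-butyldimethylsilyloxy)-2-[3,4,5-tris(benzyloxy)phenyl]chroman-8-yl]-1-[3,4,5-tris(benzyloxy)phenyl]-3-[2,4,6-tris(benzyloxy)phenyl]propan-2-ol, via aryllithium 22 (not isolated)
Conditions: 21, n-BuLi, THF, −78 °C; then 19, BF3·OEt2, −78 °C
Reagents that add atoms: none
Why: Bromine–lithium exchange followed by BF3-assisted SN2 opening of the terminal epoxide at its CH2 carbon by the aryllithium attaches the phloroglucinol ring and leaves the carbinol configuration untouched (its descriptor becomes S only because the priorities change).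

Step 16
Reactants: 23 (1R,2S)-1-[(2S,3R)-5,7-bis(benzyloxy)-3-(tert-butyldimethylsilyloxy)-2-[3,4,5-tris(benzyloxy)phenyl]chroman-8-yl]-1-[3,4,5-tris(benzyloxy)phenyl]-3-[2,4,6-tris(benzyloxy)phenyl]propan-2-ol
Product: 24 (2S,3R)-5,7-bis(benzyloxy)-8-{(1R,2S)-2-hydroxy-1-[3,4,5-tris(benzyloxy)phenyl]-3-[2,4,6-tris(benzyloxy)phenyl]propyl}-2-[3,4,5-tris(benzyloxy)phenyl]chroman-3-ol
Conditions: Bu4NF, THF, rt
Reagents that add atoms: none
Why: Fluoride-induced cleavage of the silyl ether frees the C3 hydroxyl while the benzyl ethers are inert.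

Step 17
Reactants: 24 (2S,3R)-5,7-bis(benzyloxy)-8-{(1R,2S)-2-hydroxy-1-[3,4,5-tris(benzyloxy)phenyl]-3-[2,4,6-tris(benzyloxy)phenyl]propyl}-2-[3,4,5-tris(benzyloxy)phenyl]chroman-3-ol; 25 3,4,5-tris(benzyloxy)benzoic acid (two equivalents are taken up, the second is entered under the reagents)
Product: 26 (2S,3R)-5,7-bis(benzyloxy)-8-{(1R,2S)-1-[3,4,5-tris(benzyloxy)phenyl]-2-{[3,4,5-tris(benzyloxy)benzoyl]oxy}-3-[2,4,6-tris(benzyloxy)phenyl]propyl}-2-[3,4,5-tris(benzyloxy)phenyl]chroman-3-yl 3,4,5-tris(benzyloxy)benzoate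
Conditions: 25 (4 equiv), DCC (4 equiv), DMAP, CH2Cl2, rt
Reagents that add atoms: 3,4,5-tris(benzyloxy)benzoic acid (second equivalent of 25) OC(=O)c1cc(OCc3ccccc3)c(OCc3ccccc3)c(OCc3ccccc3)c1
Why: Twofold Steglich esterification, in which one molecule of the protected gallic acid acylates the C3 hydroxyl of ring C and a second acylates the side-chain carbinol, each with loss of water to the carbodiimide; all phenols are masked and no stereocentre is touched.

Step 18
Reactants: 26 (2S,3R)-5,7-bis(benzyloxy)-8-{(1R,2S)-1-[3,4,5-tris(benzyloxy)phenyl]-2-{[3,4,5-tris(benzyloxy)benzoyl]oxy}-3-[2,4,6-tris(benzyloxy)phenyl]propyl}-2-[3,4,5-tris(benzyloxy)phenyl]chroman-3-yl 3,4,5-tris(benzyloxy)benzoate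
Product: 27 (2S,3R)-5,7-dihydroxy-8-{(1R,2S)-2-[(3,4,5-trihydroxybenzoyl)oxy]-1-(3,4,5-trihydroxyphenyl)-3-(2,4,6-trihydroxyphenyl)propyl}-2-(3,4,5-trihydroxyphenyl)chroman-3-yl 3,4,5-trihydroxybenzoate (CNP0155034.3)
Conditions: H2 (1 atm), Pd(OH)2/C, THF/MeOH, rt; handle under argon
Reagents that add atoms: none
Why: Hydrogenolysis over palladium hydroxide removes all seventeen benzyl ethers, while the two alkyl gallate esters, the diarylmethine C–C bonds and the ring-C ether are expected to survive, as with benzylated catechin gallates.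

**Compound list**

1 | 1,3-bis(benzyloxy)-5-bromobenzene | Brc1cc(OCc3ccccc3)cc(OCc3ccccc3)c1 | starting material
2 | 2,4-bis(benzyloxy)-6-bromobenzaldehyde | O=Cc1c(Br)cc(OCc3ccccc3)cc1OCc3ccccc3 | intermediate
3 | [2,4-bis(benzyloxy)-6-bromophenyl]methanol | OCc1c(Br)cc(OCc3ccccc3)cc1OCc3ccccc3 | intermediate
4 | 1,5-bis(benzyloxy)-3-bromo-2-(bromomethyl)benzene | BrCc1c(Br)cc(OCc3ccccc3)cc1OCc3ccccc3 | intermediate
5 | 1-(3,4,5-trihydroxyphenyl)ethanone | CC(=O)c1cc(O)c(O)c(O)c1 | starting material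
6 | 1-[3,4,5-tris(benzyloxy)phenyl]ethanone | CC(=O)c1cc(OCc3ccccc3)c(OCc3ccccc3)c(OCc3ccccc3)c1 | intermediate
7 | lithium 1-[3,4,5-tris(benzyloxy)phenyl]ethenolate (lithium enolate of 6) | [Li]OC(=C)c1cc(OCc3ccccc3)c(OCc3ccccc3)c(OCc3ccccc3)c1 | intermediate
8 | 3-[2,4-bis(benzyloxy)-6-bromophenyl]-1-[3,4,5-tris(benzyloxy)phenyl]propan-1-one | O=C(CCc1c(Br)cc(OCc3ccccc3)cc1OCc3ccccc3)c1cc(OCc3ccccc3)c(OCc3ccccc3)c(OCc3ccccc3)c1 | intermediate
9 | 5,7-bis(benzyloxy)-2-[3,4,5-tris(benzyloxy)phenyl]-4H-chromene | C1(c2cc(OCc3ccccc3)c(OCc3ccccc3)c(OCc3ccccc3)c2)=CCc2c(OCc3ccccc3)cc(OCc3ccccc3)cc2O1 | intermediate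
10 | [5,7-bis(benzyloxy)-2-[3,4,5-tris(benzyloxy)phenyl]chroman-3-yl](isopinocampheyl)borane, 2,3-trans with boron on C3 anti to the C2 aryl group ((2R,3R) by the sequence rule because boron ranks below carbon), isopinocampheyl from (−)-α-pinene | c1c(OCc3ccccc3)cc(OCc3ccccc3)c2c1O[C@@H](c1cc(OCc3ccccc3)c(OCc3ccccc3)c(OCc3ccccc3)c1)[C@H](B[C@H]4C[C@H]5C[C@@H]([C@@H]4C)C5(C)C)C2 | intermediate
11 | (2S,3R)-5,7-bis(benzyloxy)-2-[3,4,5-tris(benzyloxy)phenyl]chroman-3-ol | c1c(OCc3ccccc3)cc(OCc3ccccc3)c2c1O[C@@H](c1cc(OCc3ccccc3)c(OCc3ccccc3)c(OCc3ccccc3)c1)[C@H](O)C2 | intermediate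
12 | tert-butyl{[(2S,3R)-5,7-bis(benzyloxy)-2-[3,4,5-tris(benzyloxy)phenyl]chroman-3-yl]oxy}dimethylsilane | c1c(OCc3ccccc3)cc(OCc3ccccc3)c2c1O[C@@H](c1cc(OCc3ccccc3)c(OCc3ccccc3)c(OCc3ccccc3)c1)[C@H](O[Si](C)(C)C(C)(C)C)C2 | intermediate
13 | 3,4,5-tris(benzyloxy)benzaldehyde | O=Cc1cc(OCc3ccccc3)c(OCc3ccccc3)c(OCc3ccccc3)c1 | starting material
14 | ethyl (Z)-3-[3,4,5-tris(benzyloxy)phenyl]prop-2-enoate | CCOC(=O)/C=C\c1cc(OCc3ccccc3)c(OCc3ccccc3)c(OCc3ccccc3)c1 | intermediate
15 | (Z)-3-[3,4,5-tris(benzyloxy)phenyl]prop-2-en-1-ol | OC/C=C\c1cc(OCc3ccccc3)c(OCc3ccccc3)c(OCc3ccccc3)c1 | intermediate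
16 | [(2S,3R)-3-[3,4,5-tris(benzyloxy)phenyl]oxiran-2-yl]methanol | OC[C@@H]1O[C@@H]1c1cc(OCc3ccccc3)c(OCc3ccccc3)c(OCc3ccccc3)c1 | intermediate
17 | [(2S,3R)-3-[3,4,5-tris(benzyloxy)phenyl]oxiran-2-yl]methyl 4-methylbenzenesulfonate | Cc1ccc(cc1)S(=O)(=O)OC[C@@H]1O[C@@H]1c1cc(OCc3ccccc3)c(OCc3ccccc3)c(OCc3ccccc3)c1 | intermediate
18 | (2R,3R)-3-[(2S,3R)-5,7-bis(benzyloxy)-3-(tert-butyldimethylsilyloxy)-2-[3,4,5-tris(benzyloxy)phenyl]chroman-8-yl]-2-hydroxy-3-[3,4,5-tris(benzyloxy)phenyl]propyl 4-methylbenzenesulfonate | Cc1ccc(cc1)S(=O)(=O)OC[C@H](O)[C@H](c1cc(OCc3ccccc3)c(OCc3ccccc3)c(OCc3ccccc3)c1)c1c(OCc3ccccc3)cc(OCc3ccccc3)c2c1O[C@@H](c1cc(OCc3ccccc3)c(OCc3ccccc3)c(OCc3ccccc3)c1)[C@H](O[Si](C)(C)C(C)(C)C)C2 | intermediate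
19 | tert-butyl{[(2S,3R)-5,7-bis(benzyloxy)-8-{(R)-[(2R)-oxiran-2-yl][3,4,5-tris(benzyloxy)phenyl]methyl}-2-[3,4,5-tris(benzyloxy)phenyl]chroman-3-yl]oxy}dimethylsilane | C1O[C@@H]1[C@H](c1cc(OCc3ccccc3)c(OCc3ccccc3)c(OCc3ccccc3)c1)c1c(OCc3ccccc3)cc(OCc3ccccc3)c2c1O[C@@H](c1cc(OCc3ccccc3)c(OCc3ccccc3)c(OCc3ccccc3)c1)[C@H](O[Si](C)(C)C(C)(C)C)C2 | intermediate
20 | 1,3,5-tris(benzyloxy)benzene | c1(OCc3ccccc3)cc(OCc3ccccc3)cc(OCc3ccccc3)c1 | starting material
21 | 1,3,5-tris(benzyloxy)-2-bromobenzene | Brc1c(OCc3ccccc3)cc(OCc3ccccc3)cc1OCc3ccccc3 | intermediate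
22 | [2,4,6-tris(benzyloxy)phenyl]lithium | [Li]c1c(OCc3ccccc3)cc(OCc3ccccc3)cc1OCc3ccccc3 | intermediate
23 | (1R,2S)-1-[(2S,3R)-5,7-bis(benzyloxy)-3-(tert-butyldimethylsilyloxy)-2-[3,4,5-tris(benzyloxy)phenyl]chroman-8-yl]-1-[3,4,5-tris(benzyloxy)phenyl]-3-[2,4,6-tris(benzyloxy)phenyl]propan-2-ol | O[C@@H](Cc1c(OCc3ccccc3)cc(OCc3ccccc3)cc1OCc3ccccc3)[C@H](c1cc(OCc3ccccc3)c(OCc3ccccc3)c(OCc3ccccc3)c1)c1c(OCc3ccccc3)cc(OCc3ccccc3)c2c1O[C@@H](c1cc(OCc3ccccc3)c(OCc3ccccc3)c(OCc3ccccc3)c1)[C@H](O[Si](C)(C)C(C)(C)C)C2 | intermediate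
24 | (2S,3R)-5,7-bis(benzyloxy)-8-{(1R,2S)-2-hydroxy-1-[3,4,5-tris(benzyloxy)phenyl]-3-[2,4,6-tris(benzyloxy)phenyl]propyl}-2-[3,4,5-tris(benzyloxy)phenyl]chroman-3-ol | O[C@@H](Cc1c(OCc3ccccc3)cc(OCc3ccccc3)cc1OCc3ccccc3)[C@H](c1cc(OCc3ccccc3)c(OCc3ccccc3)c(OCc3ccccc3)c1)c1c(OCc3ccccc3)cc(OCc3ccccc3)c2c1O[C@@H](c1cc(OCc3ccccc3)c(OCc3ccccc3)c(OCc3ccccc3)c1)[C@H](O)C2 | intermediate
25 | 3,4,5-tris(benzyloxy)benzoic acid | OC(=O)c1cc(OCc3ccccc3)c(OCc3ccccc3)c(OCc3ccccc3)c1 | starting material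
26 | (2S,3R)-5,7-bis(benzyloxy)-8-{(1R,2S)-1-[3,4,5-tris(benzyloxy)phenyl]-2-{[3,4,5-tris(benzyloxy)benzoyl]oxy}-3-[2,4,6-tris(benzyloxy)phenyl]propyl}-2-[3,4,5-tris(benzyloxy)phenyl]chroman-3-yl 3,4,5-tris(benzyloxy)benzoate | O=C(O[C@@H](Cc1c(OCc3ccccc3)cc(OCc3ccccc3)cc1OCc3ccccc3)[C@H](c1cc(OCc3ccccc3)c(OCc3ccccc3)c(OCc3ccccc3)c1)c1c(OCc3ccccc3)cc(OCc3ccccc3)c2c1O[C@@H](c1cc(OCc3ccccc3)c(OCc3ccccc3)c(OCc3ccccc3)c1)[C@H](OC(=O)c1cc(OCc3ccccc3)c(OCc3ccccc3)c(OCc3ccccc3)c1)C2)c1cc(OCc3ccccc3)c(OCc3ccccc3)c(OCc3ccccc3)c1 | intermediate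
27 | (2S,3R)-5,7-dihydroxy-8-{(1R,2S)-2-[(3,4,5-trihydroxybenzoyl)oxy]-1-(3,4,5-trihydroxyphenyl)-3-(2,4,6-trihydroxyphenyl)propyl}-2-(3,4,5-trihydroxyphenyl)chroman-3-yl 3,4,5-trihydroxybenzoate (CNP0155034.3) | O=C(O[C@@H](Cc1c(O)cc(O)cc1O)[C@H](c1cc(O)c(O)c(O)c1)c1c(O)cc(O)c2c1O[C@@H](c1cc(O)c(O)c(O)c1)[C@H](OC(=O)c1cc(O)c(O)c(O)c1)C2)c1cc(O)c(O)c(O)c1 | target

**Step count and risks**

Total step count: 18 steps. Longest linear sequence: 12 steps (steps 1, 2, 3, 5, 6, 7, 12, 13, 15, 16, 17, 18; from 1 to 27).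

Steps most likely to fail:

Step 5. What may go wrong: ionisation and self-condensation of the electron-rich benzylic bromide or double alkylation of the enolate in the first stage; in the second stage, reduction of the C–Br bond, intermolecular C-arylation, or base-induced migration of the C2=C3 double bond. The fallback sets out from 2 and 6 and returns at 9. Claisen–Schmidt condensation of aldehyde 2 with ketone 6 (KOH, EtOH/THF, rt) should give the chalcone (E)-3-[2,4-bis(benzyloxy)-6-bromophenyl]-1-[3,4,5-tris(benzyloxy)phenyl]prop-2-en-1-one F1. Chemoselective conjugate reduction of F1 ([(Ph3P)CuH]6 cat., polymethylhydrosiloxane, toluene, rt) should give ketone 8, now isolated and purified. Copper-catalysed intramolecular enolate O-arylation of 8 (CuI, 1,10-phenanthroline, K3PO4, DMF, 100 °C) then closes ring C to 9. The C3–C4 bond here comes from an aldol condensation, the labile bromide 4 is avoided, and the two bonds are made in separate steps.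

Step 6. What may go wrong: poor facial discrimination of the flat enol ether by the chiral borane, giving low enantiomeric purity that no later step corrects. The fallback sets out from 9 and returns at 11. Hydroboration–oxidation with achiral BH3·SMe2 (THF, 0 °C; NaOH, H2O2) should give racemic trans-5,7-bis(benzyloxy)-2-[3,4,5-tris(benzyloxy)phenyl]chroman-3-ol F2. Esterification with (S)-2-methoxy-2-phenylacetic acid (DCC, DMAP, CH2Cl2) gives two diastereomeric esters, (2S,3R)-5,7-bis(benzyloxy)-2-[3,4,5-tris(benzyloxy)phenyl]chroman-3-yl (2S)-2-methoxy-2-phenylacetate F3 and (2R,3S)-5,7-bis(benzyloxy)-2-[3,4,5-tris(benzyloxy)phenyl]chroman-3-yl (2S)-2-methoxy-2-phenylacetate F4, to be separated by chromatography or crystallisation. Saponification of F3 (LiOH, THF/H2O) returns 11.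

Step 12. What may go wrong: loss of stereospecificity at the benzylic carbon through an open carbocation (partial retention), Meinwald rearrangement of the epoxide, or competing attack at C6 of ring A. The fallback sets out from 12 and returns at 18. Bromination of 12 with NBS (CH2Cl2, −20 °C), known to go to C8 in 5,7-dialkoxyflavans, should give tert-butyl{[(2S,3R)-5,7-bis(benzyloxy)-8-bromo-2-[3,4,5-tris(benzyloxy)phenyl]chroman-3-yl]oxy}dimethylsilane F5. Bromine–lithium exchange (n-BuLi, THF, −78 °C) gives [(2S,3R)-5,7-bis(benzyloxy)-3-(tert-butyldimethylsilyloxy)-2-[3,4,5-tris(benzyloxy)phenyl]chroman-8-yl]lithium F6. F6 opens epoxy tosylate 17 at the benzylic carbon with BF3·OEt2 at −78 °C by SN2 substitution with inversion, the carbanion being fixed at C8, to give 18.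

**Further compounds**

F1 | step 5 | (E)-3-[2,4-bis(benzyloxy)-6-bromophenyl]-1-[3,4,5-tris(benzyloxy)phenyl]prop-2-en-1-one | O=C(/C=C/c1c(Br)cc(OCc3ccccc3)cc1OCc3ccccc3)c1cc(OCc3ccccc3)c(OCc3ccccc3)c(OCc3ccccc3)c1
F2 | step 6 | racemic trans-5,7-bis(benzyloxy)-2-[3,4,5-tris(benzyloxy)phenyl]chroman-3-ol (1:1 mixture of the (2S,3R) and (2R,3S) enantiomers) | c1c(OCc3ccccc3)cc(OCc3ccccc3)c2c1O[C@@H](c1cc(OCc3ccccc3)c(OCc3ccccc3)c(OCc3ccccc3)c1)[C@H](O)C2.c1c(OCc3ccccc3)cc(OCc3ccccc3)c2c1O[C@H](c1cc(OCc3ccccc3)c(OCc3ccccc3)c(OCc3ccccc3)c1)[C@@H](O)C2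
F3 | step 6 | (2S,3R)-5,7-bis(benzyloxy)-2-[3,4,5-tris(benzyloxy)phenyl]chroman-3-yl (2S)-2-methoxy-2-phenylacetate | c1c(OCc3ccccc3)cc(OCc3ccccc3)c2c1O[C@@H](c1cc(OCc3ccccc3)c(OCc3ccccc3)c(OCc3ccccc3)c1)[C@H](OC(=O)[C@@H](OC)c1ccccc1)C2
F4 | step 6 | (2R,3S)-5,7-bis(benzyloxy)-2-[3,4,5-tris(benzyloxy)phenyl]chroman-3-yl (2S)-2-methoxy-2-phenylacetate | c1c(OCc3ccccc3)cc(OCc3ccccc3)c2c1O[C@H](c1cc(OCc3ccccc3)c(OCc3ccccc3)c(OCc3ccccc3)c1)[C@@H](OC(=O)[C@@H](OC)c1ccccc1)C2
F5 | step 12 | tert-butyl{[(2S,3R)-5,7-bis(benzyloxy)-8-bromo-2-[3,4,5-tris(benzyloxy)phenyl]chroman-3-yl]oxy}dimethylsilane | Brc1c(OCc3ccccc3)cc(OCc3ccccc3)c2c1O[C@@H](c1cc(OCc3ccccc3)c(OCc3ccccc3)c(OCc3ccccc3)c1)[C@H](O[Si](C)(C)C(C)(C)C)C2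
F6 | step 12 | [(2S,3R)-5,7-bis(benzyloxy)-3-(tert-butyldimethylsilyloxy)-2-[3,4,5-tris(benzyloxy)phenyl]chroman-8-yl]lithium | [Li]c1c(OCc3ccccc3)cc(OCc3ccccc3)c2c1O[C@@H](c1cc(OCc3ccccc3)c(OCc3ccccc3)c(OCc3ccccc3)c1)[C@H](O[Si](C)(C)C(C)(C)C)C2
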